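0.0130 M is what Sunday's flask gains in c(target) late in its run, for each factor e in time. Call this the gain per e-fold: the rise of c(target) while the time grows by a factor e.

| flask | substrate | reagent | free catalyst | remark | time |
|---|---|---|---|---|---|
| Wednesday's | 0.027 M | 0.60 equiv (fed, over 1.5 s) | 0.5 mol% | run made earlier |  |
| Thursday's | 0.079 M | 0.60 equiv (fed, over 1.5 s) | 0.5 mol% | run made earlier |  |
| Saturday's | 0.16 M | 0.60 equiv (fed, over 1.5 s) | 0.5 mol% | run made earlier |  |
| Sunday's | 0.10 M | 0.60 equiv (fed, over 1.5 s) | 0.28 mol% | run made earlier |  |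
| red | 0.030 M | 0.600 equiv (fed, over 1.5 s) | 0.12 mol% |  | 5.0 min |
| blue | 0.050 M | 0.150 equiv (fed, over 1.5 s) | 0.12 mol% |  | 5.0 min |
| grey | 0.20 M | 0.600 equiv (fed, over 1.5 s) | 0.3 mol% |  | 5.0 min |
| ochre | 0.10 M | 0.600 equiv (fed, over 1.5 s) | 0.5 mol% |  | 5.0 min |
| green | 0.050 M | 0.900 equiv (fed, over 1.5 s) | 0.12 mol% |  | 5.0 min |

| run | time / min | target / % | substrate / % |
|---|---|---|---|
| Wednesday's | 0.200 | 9.9 | 89.6 |
| Wednesday's | 0.667 | 28.7 | 70.5 |
| Wednesday's | 1.33 | 45.4 | 54.8 |
| Wednesday's | 2.00 | 54.1 | 45.1 |
| Wednesday's | 2.50 | 57.6 | 41.6 |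
| Thursday's | 0.200 | 15.4 | 84.1 |
| Thursday's | 0.417 | 24.1 | 75.0 |
| Thursday's | 0.667 | 31.5 | 67.8 |
| Thursday's | 1.33 | 43.1 | 56.2 |
| Thursday's | 2.50 | 52.5 | 45.8 |
| Saturday's | 0.200 | 12.8 | 86.5 |
| Saturday's | 0.417 | 18.1 | 81.5 |
| Saturday's | 0.667 | 21.1 | 77.5 |
| Saturday's | 1.33 | 25.4 | 71.4 |
| Saturday's | 2.50 | 30.7 | 66.3 |
| Sunday's | 0.200 | 9.8 | 89.9 |
| Sunday's | 0.667 | 21.2 | 78.0 |
| Sunday's | 1.33 | 29.4 | 69.1 |
| Sunday's | 2.00 | 34.9 | 63.3 |
| Sunday's | 2.50 | 37.6 | 60.4 |

(scatter of a reading: 0.3 percentage points)



- the flasks put in order of amount of target, in percent of the substrate charged, best first, at 5.0 min (red / blue / grey / ochre / green)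
- the same order at 1.0 min (red / blue / grey / ochre / green)
- the amount of target, in percent of the substrate charged of the flask you put first, at 5.0 min
- the amount of target, in percent of the substrate charged of the flask you put last, at 5.0 min

Saturday's flask is charged with 2.86 times Sunday's c(free catalyst), yet over its late stretch it gains 0.0134 M per e-fold. The two flasks differ in c(substrate) as well as in loading, so these readings say only that their late gains match, and the reckoning below carries that gain to ochre as an assumption.

Ochre has Sunday's c(substrate) and Sunday's reagent equivalents, with 1.79 times the loading. If progress runs on c(free catalyst) times time, ochre reaches Sunday's last reading of 37.6 % at 1.40 min. From there to 5.0 min the gain adds 17 percentage points, so the first round of this reckoning gives 54.1 %.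

That answer goes back into the chain. It lies close to what 0.600 equiv of reagent, the limiting reagent, allows if each target takes one reagent, but Sunday's stretch ended lower. The slope is therefore the weak link. Thursday's stretch lies higher, from 43.1 % to 52.5 %, and its gain is lower, 0.0118 M. The second round with that gain gives 52.6 % for ochre, and this reckoning commits to that.

The forecast reads: “Late rates follow about 0.013 M/t regardless of loading”. It orders the flasks ochre > green > red > grey > blue at 5.0 min and ochre > grey > green > red > blue at 1.0 min, with 52 % for ochre and 14.3 % for blue. Its top lies below this reckoning's 52.6 %.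

At 5.0 min the flasks stand ochre > green > red > grey > blue, with ochre at 54.7 % and blue at 14.9 %. At 1.0 min they stand ochre > green > grey > red > blue: green, at 18.1 %, is above grey, at 16.7 %, and the forecast had this pair the other way round.

    2 catalyst intermediate C → spent catalyst (k = 2420 M⁻¹ s⁻¹)
    catalyst intermediate B → catalyst intermediate C (k = 19.2 s⁻¹)
    substrate + catalyst intermediate A ⇌ catalyst intermediate B (K = 98.0 M⁻¹, k = 191 M⁻¹ s⁻¹)
    2 substrate → self-condensation product (k = 0.00114 M⁻¹ s⁻¹)
    reagent + free catalyst → catalyst intermediate A (k = 338 M⁻¹ s⁻¹)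
    catalyst intermediate C → free catalyst + target (k = 17.8 s⁻¹)

In ochre at 5.00 min, catalyst intermediate C goes to free catalyst and target 1790 times as fast as to spent catalyst, and spent catalyst holds 93.8 % of the catalyst charged. From 1.0 min to 5.0 min ochre gains 0.0133 M per e-fold, against 0.0130 M from Sunday's flask. Read at 3.0 min, ochre holds 48.2 % of target, and 0.0130 M counted back from 54.7 % gives 48.0 %.

The runs are calculated on assumed constants, and the scatter is random.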